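The numbers were drawn at random within sensible limits; what happens was integrated by code.

The slowness of this flask sits at its end, in a thin tail where the partners of a second-order step have both been diluted, so we first ask where that tail is heading.

Z 0.14 M (fed, over 20 s); G 0.140 M; D 0.0280 M; time 1.5 min; the fed solution adds 0.50 times the starting volume

    Z + G → Z.G (k1 = 0.615 M⁻¹ s⁻¹)
    Z + G → J (k2 = 0.408 M⁻¹ s⁻¹)
    Z + G → E (k3 = 0.0773 M⁻¹ s⁻¹)
    G + D → G.D (k4 = 2.76 M⁻¹ s⁻¹)

1. why nothing more happens at 1.5 min, or that something still does (G has run out first / all of Z has reacted / it is still moving / forward and back rates have come level)
2. how much of the Z has reacted by 1.5 min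
3. how much Z.G there is at 1.5 min, in percent of the Z charged
4. how much J there is at 1.5 min, in percent of the Z charged
5. how much E there is at 1.5 min, in percent of the Z charged
6. amount of Z.G if the flask were left three thousand times as long, in percent of the Z charged

- amounts are per litre of the starting volume; all of the dose is in the solution fed
- the reaction counts as stopped when no species that holds the Z changes by six tenths of a point or more over the second half of the time
- run time (flask): 1.5 min

In the charged G, D has a half-life of 1.79 s, shorter than the 20 s of dosing, so we give D its full 0.0280 M of G. That makes G the limiting reagent towards Z, and the ceiling is 80.0%, the ratio of the G spared by D to the Z charged, a stoichiometric imbalance of the kind that caps a step growth. The Z steps share the same reactants, so their products divide by their constants, which gives Z.G a share of 55.9% and a final 44.7%.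

For the time course we count the dose as arriving at the middle of the dosing, into the full volume. That leaves 80.0 s at a summed constant of 1.10 M⁻¹ s⁻¹, from [Z] = 0.0933 M and [G] = 0.0747 M, which differ by 0.0187 M. Our first way treats the two as equal, so that 1/[G] grows in a straight line; this gives [G] = 0.009860 M and a conversion of 69.4%. Our second way keeps the difference, so that ln([Z]/[G]) rises steadily from the logarithm of the inverse ceiling. This gives [Z]/[G] = 6.46, [G] = 0.003425 M and a conversion of 76.3%.

The two part by 6.9 percentage points, and the first is the one that cheats, since it holds [Z] equal to [G] where the second finds that ratio at 6.46. We commit to the second, with Z.G 42.7%, J 28.3% and E 5.36%. The same sum at 0.750 min puts the conversion 9.1 points lower, so we say the flask is still moving.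

The forecast says it is still moving, with conversion 76.3%, Z.G 42.6%, J 28.3%, E 5.4% and, in the long run, Z.G 44.7%, on the ground that “the slow tail with dilute G is still shifting the Z species”.

The flask gives it is still moving, with conversion 76.4%, Z.G 42.7%, J 28.3%, E 5.37% and, in the long run, Z.G 44.7%. G stands at 3.7% of its charge at 1.50 min, and by 15.0 min the conversion reads 80.0%, at the ceiling of 80.0%. A larger charge of Z moves these answers: in a neighbour flask with 0.56 M of Z, the same ratio with D given its full share reads 20.0%, and its Z.G 11.2%, but that flask gives a higher conversion of 20.4% and Z.G 11.4% at 1.50 min, with G at 0% of its charge and D still at 7.68% of its own.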